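All runs were computed with constants of no real substance, noise included.

Early in both earlier runs X disappears fast, and the bench habit is to call that first order: equal times take equal fractions, whatever the charge. So I work with the fraction left and not with the fraction made.

| flask | X | remark | time |
|---|---|---|---|
| east | 0.75 M | run made earlier |  |
| north | 1.1 M | run made earlier |  |
| flask | 1.5 M |  | 5.0 h |

| run | time / h | D / % | Z / % | G / % |
|---|---|---|---|---|
| east | 0.833 | 21.2 | 5.0 | 4.0 |
| east | 1.50 | 33.8 | 8.5 | 3.4 |
| east | 2.50 | 49.8 | 7.4 | 5.6 |
| east | 3.00 | 56.4 | 6.9 | 5.6 |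
| east | 4.00 | 64.1 | 6.6 | 4.1 |
| east | 5.00 | 70.3 | 5.0 | 3.7 |
| east | 6.00 | 75.8 | 5.1 | 2.8 |
| north | 0.333 | 7.9 | 2.9 | 1.6 |
| north | 1.00 | 22.1 | 6.0 | 3.7 |
| north | 1.50 | 34.4 | 10.0 | 3.6 |
| north | 2.50 | 46.1 | 9.2 | 6.8 |
| north | 4.00 | 61.8 | 10.2 | 6.0 |
| north | 5.00 | 67.6 | 6.9 | 5.4 |
| north | 6.00 | 75.0 | 6.0 | 3.8 |

(scatter of a reading: 1 percentage point)

- percentages count the X that a species holds: one G or Z counts as two
- D is meant together with its Z
- in an amount of D, one Z counts as one D

- amount of D in the flask at 5.0 h, in percent of the X charged
- amount of Z in the flask at 5.0 h, in percent of the X charged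
- amount of G in the flask at 5.0 h, in percent of the X charged
- amount of X in the flask at 5.0 h, in percent of the X charged

X is not read, but D counts its Z, so free X is the charge minus D, minus G, minus half of Z. At 5.00 h the east run keeps 23.5% and the north run 23.6%. My leaving constant (the apparent first-order constant), the natural logarithm of one over the fraction left, divided by the time, is then 0.289 h⁻¹. At 1.00 h the north run gave 0.340 h⁻¹, so the constant slips with time, and I use the late one. For the flask it leaves 23.6% of X.

Some of what has left X sits in G and, beside D, in Z, though. That held part, G plus half of Z, reads 6.20% in the east run and 8.85% in the north run, a ratio of 1.43 against 1.47 for the charges. Between these two runs the held part follows the charge, so the flask, charged 1.36 times the north run, should hold 12.1%. That is about half of its free X, against 0.264 in the east run. Here the rule stops working for D, and I reckon D as what remains: 64.4%.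

The forecast gives D 66% (62% to 71%), Z 9.5% (7% to 12.5%), G 7% (5% to 9.5%) and X 22% (17% to 26%), noting that “Z and G readings scale about with concentration”. Its D stands above mine and its X below mine.

The flask gives D 66.7%, Z 10.5%, G 7.04% and X 21.0%, inside the forecast's ranges.

    2 X ⇌ G (K = 0.217 L mol⁻¹, k = 4.85 × 10⁻⁴ L mol⁻¹ min⁻¹)
    X → D (k = 0.00479 min⁻¹)
    X + D ⇌ Z, settled at all times (K = 0.270 L mol⁻¹)

The flask's leaving constant comes to 0.312 h⁻¹, a little higher than the 0.289 h⁻¹ read from the north run, and its held part comes to 12.3% of its charge, close to my 12.1%. A neighbouring flask is the same but charged with 0.60 M of X. With 0.289 h⁻¹ I reckon 23.6% of X left in it and 4.83% held, so D at 71.6%. That neighbouring flask gives X 22.5% and D 71.7%.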